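**Plan**
- Retrosynthesis: remove the allyl helper ether; cut the 2H-chromene bonds C4–C4a and O1–C2 together (prenal plus a prenylated benzophenone); cut the C-prenyl bond; undo the protecting-group shuffle; cut the aryl–carbonyl bond (phloroglucinol plus 3-hydroxybenzonitrile).
- Forward: ring A and ring B are joined through the ketone first; one ortho oxygen of ring A is capped as an allyl ether (MOM on, allyl on, MOM off); the prenyl chain is attached at C3; the pyran ring is annulated in the penultimate step; the allyl group is removed last.
- Enabling feature: in ring A the free 4-hydroxyl and the adjacent unsubstituted C5 form the enol-like C=C–OH unit of an acylresorcinol, a 1,3-C,O-bis-nucleophile that takes up C1 and C3 of prenal; C5 and O4 become C4a and O1 of the chromene.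
- Helper: the 6-O-allyl ether on the other flank of C5 leaves O4 as the only oxygen able to close the pyran, so the aroyl group ends para to the ring oxygen.
- Stereochemistry: the target has no stereocentre; the ring alkene is cis by ring constraint and the prenyl alkene carries two identical methyl groups.

Key step: step 6

Remark: compounds 1, 2, 8 and 10 are taken as commercial; ring A positions in the benzophenones are numbered from the ketone-bearing carbon C1.

**Step 1**
Reactants: 1 benzene-1,3,5-triol (phloroglucinol); 2 3-hydroxybenzonitrile
Product: 4 (3-hydroxyphenyl)(2,4,6-trihydroxyphenyl)methanone, via ketiminium chloride 3 (not isolated)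
Conditions: ZnCl2, HCl (g), Et2O, 0 °C; then H2O, 100 °C
Reagents that add atoms: water, O
Why: Houben–Hoesch acylation, in which the nitrile activated by HCl and ZnCl2 is attacked by the symmetric, highly nucleophilic phloroglucinol (no regiochemical issue, and the ketiminium salt 3 deactivates the ring against a second acylation) and hydrolysis of 3 gives the ketone.

**Step 2**
Reactants: 4 (3-hydroxyphenyl)(2,4,6-trihydroxyphenyl)methanone
Product: 5 [2-hydroxy-4,6-bis(methoxymethoxy)phenyl][3-(methoxymethoxy)phenyl]methanone
Conditions: MOMCl (3.3 equiv), i-Pr2NEt, CH2Cl2, 0 °C to rt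
Reagents that add atoms: chloromethyl methyl ether (MOMCl), COCCl
Why: Williamson-type MOM ether formation under amine base should take the 4-hydroxyl, the ring B hydroxyl and one of the two equivalent ortho hydroxyls, after which the last ortho hydroxyl is locked in a strong hydrogen bond to the ketone and stays free, the standard partial protection of 2,4,6-trihydroxyaryl ketones.

**Step 3**
Reactants: 5 [2-hydroxy-4,6-bis(methoxymethoxy)phenyl][3-(methoxymethoxy)phenyl]methanone
Product: 6 [2,4-bis(methoxymethoxy)-6-(prop-2-en-1-yloxy)phenyl][3-(methoxymethoxy)phenyl]methanone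
Conditions: allyl bromide, K2CO3, DMF, 50 °C
Reagents that add atoms: allyl bromide, C=CCBr
Why: Williamson etherification of the remaining chelated phenol under the more forcing K2CO3/DMF conditions installs the allyl ether that later blocks this oxygen in the key step, and the MOM ethers are stable to base.

**Step 4**
Reactants: 6 [2,4-bis(methoxymethoxy)-6-(prop-2-en-1-yloxy)phenyl][3-(methoxymethoxy)phenyl]methanone
Product: 7 [2,4-dihydroxy-6-(prop-2-en-1-yloxy)phenyl](3-hydroxyphenyl)methanone
Conditions: 3 M HCl, MeOH, 50 °C
Reagents that add atoms: none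
Why: Acid-catalysed transacetalisation of the three MOM acetals to dimethoxymethane should free the phenols while the allyl aryl ether and the diaryl ketone are inert to dilute methanolic HCl, and the acid step is placed before any acid-sensitive alkene is present.

**Step 5**
Reactants: 7 [2,4-dihydroxy-6-(prop-2-en-1-yloxy)phenyl](3-hydroxyphenyl)methanone; 8 1-bromo-3-methylbut-2-ene (prenyl bromide)
Product: 9 [2,4-dihydroxy-3-(3-methylbut-2-en-1-yl)-6-(prop-2-en-1-yloxy)phenyl](3-hydroxyphenyl)methanone
Conditions: KOH (1.0 equiv), H2O, 0 °C to rt
Reagents that add atoms: none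
Why: C-alkylation of the ambident phenoxide of an acylresorcinol (nuclear prenylation), in which one equivalent of KOH ionises only the 4-hydroxyl (the most acidic, a vinylogous carboxylic acid), water solvates the oxygen and steers the allylic bromide to carbon, and C3 between the two free hydroxyls is the most nucleophilic ring position.

**Step 6**
Reactants: 9 [2,4-dihydroxy-3-(3-methylbut-2-en-1-yl)-6-(prop-2-en-1-yloxy)phenyl](3-hydroxyphenyl)methanone; 10 3-methylbut-2-enal (prenal)
Product: 12 [7-hydroxy-2,2-dimethyl-8-(3-methylbut-2-en-1-yl)-5-(prop-2-en-1-yloxy)-2H-chromen-6-yl](3-hydroxyphenyl)methanone, via oxatriene quinone methide 11 (not isolated)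
Conditions: ethylenediammonium diacetate (20 mol %), toluene, 110 °C
Reagents that add atoms: none
Why: Ethylenediammonium diacetate turns 10 into an iminium ion that ring A of 9 attacks through C5, the only unsubstituted carbon ortho to the free 4-hydroxyl (aldol/Mannich-type C–C bond formation); loss of the amine then gives the 1-oxatriene 11, a vinylogous ortho-quinone methide whose carbonyl oxygen is O4. Thermal disrotatory oxa-6π electrocyclization of 11 forms the O–C(CH3)2 bond and restores the aromatic sextet, which makes the closure irreversible. The closest known reaction type is the amine-salt-catalysed formal [3+3] annulation of resorcinols and acylresorcinols with α,β-unsaturated aldehydes (Knoevenagel condensation followed by oxa-6π electrocyclization, the classical chromenylation with prenal or citral). The pyran ring is closed pericyclically, with all six ring atoms part of the oxatriene, and not by an ionic 6-endo addition; no stereocentre arises because C2 carries two methyl groups. The step needs site selectivity on carbon and on oxygen: C3 is blocked by the prenyl group and ring B is a simple phenol too weakly nucleophilic to condense, while the 6-O-allyl ether leaves the 4-hydroxyl as the only oxygen next to C5 that can become the dienone carbonyl, the 2-hydroxyl being remote from C5 and tied up in the hydrogen bond to the ketone. Toluene at reflux stays well below the temperature of an aromatic Claisen rearrangement of the allyl ether, and the weakly acidic catalyst should not cyclise the prenyl group onto the neighbouring phenol.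

**Step 7**
Reactants: 12 [7-hydroxy-2,2-dimethyl-8-(3-methylbut-2-en-1-yl)-5-(prop-2-en-1-yloxy)-2H-chromen-6-yl](3-hydroxyphenyl)methanone
Product: 13 [5,7-dihydroxy-2,2-dimethyl-8-(3-methylbut-2-en-1-yl)-2H-chromen-6-yl](3-hydroxyphenyl)methanone
Conditions: Pd(PPh3)4 (5 mol %), morpholine, THF, rt
Reagents that add atoms: none
Why: Tsuji–Trost-type deallylation, in which zerovalent palladium ionises the aryl allyl ether to a π-allylpalladium complex and a ketone-stabilised phenoxide, morpholine traps the allyl fragment, and the C-prenyl group and the chromene alkene carry no leaving group and should stay untouched under these neutral conditions.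

**Compound list**
1 | benzene-1,3,5-triol (phloroglucinol) | Oc1cc(O)cc(O)c1 | starting material
2 | 3-hydroxybenzonitrile | N#Cc1cccc(O)c1 | starting material
3 | (3-hydroxyphenyl)(2,4,6-trihydroxyphenyl)methaniminium chloride | [Cl-].[NH2+]=C(c1cccc(O)c1)c1c(O)cc(O)cc1O | intermediate
4 | (3-hydroxyphenyl)(2,4,6-trihydroxyphenyl)methanone | O=C(c1cccc(O)c1)c1c(O)cc(O)cc1O | intermediate
5 | [2-hydroxy-4,6-bis(methoxymethoxy)phenyl][3-(methoxymethoxy)phenyl]methanone | COCOc1cc(O)c(C(=O)c2cccc(OCOC)c2)c(OCOC)c1 | intermediate
6 | [2,4-bis(methoxymethoxy)-6-(prop-2-en-1-yloxy)phenyl][3-(methoxymethoxy)phenyl]methanone | C=CCOc1cc(OCOC)cc(OCOC)c1C(=O)c1cccc(OCOC)c1 | intermediate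
7 | [2,4-dihydroxy-6-(prop-2-en-1-yloxy)phenyl](3-hydroxyphenyl)methanone | C=CCOc1cc(O)cc(O)c1C(=O)c1cccc(O)c1 | intermediate
8 | 1-bromo-3-methylbut-2-ene (prenyl bromide) | CC(C)=CCBr | starting material
9 | [2,4-dihydroxy-3-(3-methylbut-2-en-1-yl)-6-(prop-2-en-1-yloxy)phenyl](3-hydroxyphenyl)methanone | C=CCOc1cc(O)c(CC=C(C)C)c(O)c1C(=O)c1cccc(O)c1 | intermediate
10 | 3-methylbut-2-enal (prenal) | CC(C)=CC=O | starting material
11 | 3-hydroxy-4-(3-hydroxybenzoyl)-2-(3-methylbut-2-en-1-yl)-6-(3-methylbut-2-en-1-ylidene)-5-(prop-2-en-1-yloxy)cyclohexa-2,4-dien-1-one | C=CCOC1=C(C(=O)c2cccc(O)c2)C(O)=C(CC=C(C)C)C(=O)C1=CC=C(C)C | intermediate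
12 | [7-hydroxy-2,2-dimethyl-8-(3-methylbut-2-en-1-yl)-5-(prop-2-en-1-yloxy)-2H-chromen-6-yl](3-hydroxyphenyl)methanone | C=CCOc1c2C=CC(C)(C)Oc2c(CC=C(C)C)c(O)c1C(=O)c1cccc(O)c1 | intermediate
13 | [5,7-dihydroxy-2,2-dimethyl-8-(3-methylbut-2-en-1-yl)-2H-chromen-6-yl](3-hydroxyphenyl)methanone | CC(C)=CCc1c(O)c(C(=O)c2cccc(O)c2)c(O)c2c1OC(C)(C)C=C2 | target

**Step count and risks**
Total step count: 7. Longest linear sequence: 7 steps (from 1 and 2 to 13).

Steps most likely to fail:

Step 5. The nuclear prenylation may be eroded by competing O-alkylation, by double alkylation and by alkylation of the ring B phenol. Some prenyl may also enter C5 instead of C3; that isomer would still lead to 13 after annulation at C3 and deallylation, but only if closure again takes place on the 4-oxygen, which is then favoured by the hydrogen bond of the 2-hydroxyl and no longer enforced by the ether. The fallback sets out from 5. The free chelated hydroxyl is O-prenylated with 8 (K2CO3, DMF) to [2,4-bis(methoxymethoxy)-6-[(3-methylbut-2-en-1-yl)oxy]phenyl][3-(methoxymethoxy)phenyl]methanone F1. Heating F1 in N,N-diethylaniline at about 200 °C should bring about an aromatic Claisen rearrangement followed by a Cope rearrangement, which carries the prenyl group to the para carbon and gives [6-hydroxy-2,4-bis(methoxymethoxy)-3-(3-methylbut-2-en-1-yl)phenyl][3-(methoxymethoxy)phenyl]methanone F2. The liberated hydroxyl is allylated (allyl bromide, K2CO3, DMF) to [2,4-bis(methoxymethoxy)-3-(3-methylbut-2-en-1-yl)-6-(prop-2-en-1-yloxy)phenyl][3-(methoxymethoxy)phenyl]methanone F3, and removal of the three MOM groups (HCl, MeOH, rt) comes back to the route at 9.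

Step 6. Condensation at a carbon flanked by two oxygen substituents on a ketone-deactivated ring may be slow, so that self-condensation of prenal or oligomerisation of the quinone methide takes over. The fallback sets out from 9 and replaces the intermolecular condensation by a tethered pericyclic cascade. The most acidic 4-hydroxyl is alkylated with 3-chloro-3-methylbut-1-yne (K2CO3, KI, CuI, acetone, 56 °C) to [2-hydroxy-3-(3-methylbut-2-en-1-yl)-4-[(2-methylbut-3-yn-2-yl)oxy]-6-(prop-2-en-1-yloxy)phenyl](3-hydroxyphenyl)methanone F4. Heating F4 in xylene at 140 °C should trigger the aromatic propargyl Claisen rearrangement to C5, enolisation, a 1,5-hydrogen shift and oxa-6π closure, again onto O4 because the allyl ether blocks the other flank, and the sequence comes back to the route at 12.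

Step 1. Activation of the aryl nitrile may be sluggish and the free phenol of 2 may be diverted into O-imidate formation, giving low conversion. The fallback sets out from 1. Friedel–Crafts acylation with 3-methoxybenzoyl chloride (AlCl3, nitrobenzene, rt to 60 °C) should give (3-methoxyphenyl)(2,4,6-trihydroxyphenyl)methanone F5, and demethylation of F5 (BBr3, CH2Cl2, −78 °C to rt) comes back to the route at 4.

**Further compounds**
F1 | step 5 | [2,4-bis(methoxymethoxy)-6-[(3-methylbut-2-en-1-yl)oxy]phenyl][3-(methoxymethoxy)phenyl]methanone | CC(C)=CCOc1cc(OCOC)cc(OCOC)c1C(=O)c1cccc(OCOC)c1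
F2 | step 5 | [6-hydroxy-2,4-bis(methoxymethoxy)-3-(3-methylbut-2-en-1-yl)phenyl][3-(methoxymethoxy)phenyl]methanone | COCOc1cc(O)c(C(=O)c2cccc(OCOC)c2)c(OCOC)c1CC=C(C)C
F3 | step 5 | [2,4-bis(methoxymethoxy)-3-(3-methylbut-2-en-1-yl)-6-(prop-2-en-1-yloxy)phenyl][3-(methoxymethoxy)phenyl]methanone | C=CCOc1cc(OCOC)c(CC=C(C)C)c(OCOC)c1C(=O)c1cccc(OCOC)c1
F4 | step 6 | [2-hydroxy-3-(3-methylbut-2-en-1-yl)-4-[(2-methylbut-3-yn-2-yl)oxy]-6-(prop-2-en-1-yloxy)phenyl](3-hydroxyphenyl)methanone | C=CCOc1cc(OC(C)(C)C#C)c(CC=C(C)C)c(O)c1C(=O)c1cccc(O)c1
F5 | step 1 | (3-methoxyphenyl)(2,4,6-trihydroxyphenyl)methanone | COc1cccc(C(=O)c2c(O)cc(O)cc2O)c1
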